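**Plan**

Retrosynthesis first removes the O–CH3 bond of the ring A 4-methoxyl, then opens ring A at its C1–C6 bond, then cuts the depside O4'–C(=O) bond, the C–Cl bond and the chain C4–C5 bond.
The enabling feature is ring A itself: C1 carries the depside carbonyl, C2 OH, C3 Cl, C4 OMe, C5 H and C6 CH3, the pattern of a folded linear C8 poly-β-carbonyl chain whose C4 bears the chlorine and whose C1 is already the ester of ring B O4'.
Forward, the chain is assembled on a dioxinone: its γ-carbon (chain C4) is acylated with a ketal-masked acetoacetyl unit (C5–C8), C4 is chlorinated while it is the only doubly activated carbon, and the ketal is removed.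
Thermolysis then releases the acylketene, which is captured by the free 4-OH of methyl orsellinate, so ring B is present intact and the ester bond exists before ring A does.
Ring A is closed last by aldol condensation of chain C2 onto C7 and aromatisation, and the one unchelated phenol is methylated.
The target has no stereocentre; the transient CHCl and aldol centres are erased on aromatisation.

Key step: step 6

Remark: open-chain compounds are drawn as single tautomers although keto–enol mixtures are expected. The CHCl centre of 6, 7 and 9 is racemic and labile, which is immaterial here. Compound 1 is the commercial ethylene ketal of ethyl acetoacetate.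

**Route**

Step 1
Reactants: 1 ethyl (2-methyl-1,3-dioxolan-2-yl)acetate
Product: 2 N-methoxy-N-methyl-2-(2-methyl-1,3-dioxolan-2-yl)acetamide
Conditions: MeNHOMe·HCl (1.5 equiv), iPrMgCl (3.0 equiv), THF, −20 to 0 °C
Reagents that add atoms: N,O-dimethylhydroxylamine hydrochloride, CNOC.Cl
Why: Weinreb amide formation by aminolysis of the ester with the chloromagnesium amide made in the flask is standard and should leave the base-stable dioxolane untouched.

Step 2
Reactants: 3 2,2,6-trimethyl-4H-1,3-dioxin-4-one; 2 N-methoxy-N-methyl-2-(2-methyl-1,3-dioxolan-2-yl)acetamide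
Product: 5 2,2-dimethyl-6-[3-(2-methyl-1,3-dioxolan-2-yl)-2-oxopropyl]-4H-1,3-dioxin-4-one, via lithium dienolate 4 (not isolated)
Conditions: 3 (2.0 equiv), LiN(SiMe3)2 (2.0 equiv), THF, −78 °C; then 2, −78 to −30 °C; aq NH4Cl
Reagents that add atoms: none
Why: Vinylogous Claisen-type acylation, in which the lithium dienolate reacts at its γ-carbon with the Weinreb amide and the chelated tetrahedral adduct should prevent over-addition until work-up releases the ketone.

Step 3
Reactants: 5 2,2-dimethyl-6-[3-(2-methyl-1,3-dioxolan-2-yl)-2-oxopropyl]-4H-1,3-dioxin-4-one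
Product: 6 6-[1-chloro-3-(2-methyl-1,3-dioxolan-2-yl)-2-oxopropyl]-2,2-dimethyl-4H-1,3-dioxin-4-one (racemic)
Conditions: MgCl2 (1.2 equiv), pyridine (2.0 equiv), CH2Cl2, 0 °C; then NCS (1.0 equiv), 0 °C
Reagents that add atoms: N-chlorosuccinimide, O=C1CCC(=O)N1Cl
Why: Electrophilic α-chlorination of an active methylene by soft enolisation, which should place the chlorine on chain C4 because this CH2 is the only carbon flanked by both the ketone and the vinylogous ester (the site at which such magnesium enolates are known to be C-acylated), whereas C6 lies between a ketone and a ketal.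

Step 4
Reactants: 6 6-[1-chloro-3-(2-methyl-1,3-dioxolan-2-yl)-2-oxopropyl]-2,2-dimethyl-4H-1,3-dioxin-4-one
Product: 7 6-(1-chloro-2,4-dioxopentyl)-2,2-dimethyl-4H-1,3-dioxin-4-one
Conditions: pyridinium p-toluenesulfonate (0.2 equiv), acetone–H2O (10:1), 50 °C
Reagents that add atoms: water, O
Why: Acid-catalysed ketal hydrolysis under transketalisation conditions should free the C7 ketone, since exchange at the dioxinone (itself an acetone ketal) is degenerate in acetone and the α-chloro ketone is stable to mild acid.

Step 5
Reactants: 7 6-(1-chloro-2,4-dioxopentyl)-2,2-dimethyl-4H-1,3-dioxin-4-one; 8 methyl orsellinate (methyl 2,4-dihydroxy-6-methylbenzoate)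
Product: 10 3-hydroxy-4-(methoxycarbonyl)-5-methylphenyl (3E)-4-chloro-3-hydroxy-5,7-dioxooct-3-enoate (chelated enol of the aryl 4-chloro-3,5,7-trioxooctanoate), via acylketene 9 (not isolated)
Conditions: 8 (3 equiv), toluene, 110 °C, slow addition of 7; crude product used directly
Reagents that add atoms: none
Why: Thermal retro-hetero-Diels–Alder fragmentation of the dioxinone gives acetone and an acylketene, which the unchelated 4-OH of 8 should capture in preference to the 2-OH locked in a hydrogen bond to the ester (the established dioxinone acylketene esterification of alcohols and phenols), so the ester bond is made before either ortho substituent of ring A exists.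

Step 6
Reactants: 10 3-hydroxy-4-(methoxycarbonyl)-5-methylphenyl (3E)-4-chloro-3-hydroxy-5,7-dioxooct-3-enoate
Product: 12 3-hydroxy-4-(methoxycarbonyl)-5-methylphenyl 3-chloro-2,4-dihydroxy-6-methylbenzoate, via aldol adduct 11 (not isolated)
Conditions: Et3N (1.5 equiv), CH2Cl2, 0 °C to rt; then CF3CO2H, 0 °C to rt
Reagents that add atoms: none
Why: Et3N reversibly enolises the chain, and although the chlorinated C4 methine is the most acidic site its enolate has no ring-forming outlet, so the reaction should drain through the C2 enolate (flanked by the aryl ester and the C3 ketone), which adds to the C7 methyl ketone and makes the chain C2–C7 bond, that is the ring A C1–C6 bond, in aldol adduct 11. CF3CO2H then dehydrates the tertiary carbinol and the C3 and C5 carbonyls enolise, so ring A aromatises with hydroxyls at C2 and C4, the methyl at C6 and the chlorine, carried on chain C4, fixed at C3. The closest known reaction is the biomimetic aldol aromatisation of 3,5,7-triketo esters, obtained by acylketene capture, to 2,4-dihydroxy-6-alkylbenzoates, here run on an aryl ester with a 4-chloro substituent. Ring A closes by 6-exo-trig attack on the C7 carbonyl, 6-(enolexo)-exo-trig when the nucleophile is written as the ester enolate and 6-(enolendo)-exo-trig as the C3 ketone enolate, both favourable modes. No stereocentre survives, since the three centres of 11 are erased on aromatisation. The selectivity needed is aldol closure over Claisen closure (C6 onto C1), enol lactonisation (the C5 enol oxygen onto C1) and ketene-forming loss of the ring B aryloxide, and it should be secured by the greater electrophilicity of the methyl ketone compared with the ester carbonyl, the weak amine base in an aprotic solvent at low temperature, and the acid switch that makes the aldol irreversible through dehydration.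

Step 7
Reactants: 12 3-hydroxy-4-(methoxycarbonyl)-5-methylphenyl 3-chloro-2,4-dihydroxy-6-methylbenzoate
Product: 13 3-hydroxy-4-(methoxycarbonyl)-5-methylphenyl 3-chloro-2-hydroxy-4-methoxy-6-methylbenzoate (target)
Conditions: MeI (1.05 equiv), K2CO3 (1.05 equiv), acetone, rt
Reagents that add atoms: iodomethane, CI
Why: Williamson ether synthesis with one equivalent of base and electrophile should alkylate only the ring A 4-OH, the single phenol not tied into a hydrogen bond with an ortho ester carbonyl and the most acidic one (para to the ester, ortho to chlorine), as in the known selective 4-O-alkylation of 2,4-dihydroxybenzoates.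

**Compound list**

1 | ethyl (2-methyl-1,3-dioxolan-2-yl)acetate | CCOC(=O)CC1(C)OCCO1 | starting material
2 | N-methoxy-N-methyl-2-(2-methyl-1,3-dioxolan-2-yl)acetamide | CON(C)C(=O)CC1(C)OCCO1 | intermediate
3 | 2,2,6-trimethyl-4H-1,3-dioxin-4-one | CC1=CC(=O)OC(C)(C)O1 | starting material
4 | lithium 2,2-dimethyl-6-methylidene-6H-1,3-dioxin-4-olate (lithium dienolate of 3) | [Li+].[O-]C1=CC(=C)OC(C)(C)O1 | intermediate
5 | 2,2-dimethyl-6-[3-(2-methyl-1,3-dioxolan-2-yl)-2-oxopropyl]-4H-1,3-dioxin-4-one | CC1(C)OC(=O)C=C(CC(=O)CC2(C)OCCO2)O1 | intermediate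
6 | 6-[1-chloro-3-(2-methyl-1,3-dioxolan-2-yl)-2-oxopropyl]-2,2-dimethyl-4H-1,3-dioxin-4-one (racemic) | CC1(C)OC(=O)C=C(C(Cl)C(=O)CC2(C)OCCO2)O1 | intermediate
7 | 6-(1-chloro-2,4-dioxopentyl)-2,2-dimethyl-4H-1,3-dioxin-4-one (racemic, keto form drawn) | CC(=O)CC(=O)C(Cl)C1=CC(=O)OC(C)(C)O1 | intermediate
8 | methyl orsellinate (methyl 2,4-dihydroxy-6-methylbenzoate) | COC(=O)c1c(C)cc(O)cc1O | starting material
9 | 4-chlorooct-1-ene-1,3,5,7-tetrone (acylketene) | CC(=O)CC(=O)C(Cl)C(=O)C=C=O | intermediate
10 | 3-hydroxy-4-(methoxycarbonyl)-5-methylphenyl (3E)-4-chloro-3-hydroxy-5,7-dioxooct-3-enoate | CC(=O)CC(=O)/C(Cl)=C(\O)CC(=O)Oc1cc(C)c(C(=O)OC)c(O)c1 | intermediate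
11 | 3-hydroxy-4-(methoxycarbonyl)-5-methylphenyl 3-chloro-6-hydroxy-6-methyl-2,4-dioxocyclohexane-1-carboxylate (mixture of diastereomers and tautomers) | COC(=O)c1c(C)cc(OC(=O)C2C(=O)C(Cl)C(=O)CC2(C)O)cc1O | intermediate
12 | 3-hydroxy-4-(methoxycarbonyl)-5-methylphenyl 3-chloro-2,4-dihydroxy-6-methylbenzoate | COC(=O)c1c(C)cc(OC(=O)c2c(C)cc(O)c(Cl)c2O)cc1O | intermediate
13 | 3-hydroxy-4-(methoxycarbonyl)-5-methylphenyl 3-chloro-2-hydroxy-4-methoxy-6-methylbenzoate (CNP0146021.0) | COC(=O)c1c(C)cc(OC(=O)c2c(C)cc(OC)c(Cl)c2O)cc1O | target

**Step count and risks**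

Total step count: 7. Longest linear sequence: 7 steps (1 to 13).

Steps most likely to fail:

Step 6. The ring B aryloxide is a good leaving group, so Claisen closure, enol lactonisation or base-induced ketene formation may expel it before the aldol closure takes place. The fallback sets out from 7 and comes back at 13; it performs the fold on an ester that cannot leave and makes the depside bond afterwards by classical esterification. Compound 7 would be heated with allyl alcohol in toluene at 110 °C to give allyl 4-chloro-3,5,7-trioxooctanoate F1. Treatment with Et3N in CH2Cl2 and then CF3CO2H should aromatise it to allyl 3-chloro-2,4-dihydroxy-6-methylbenzoate F2. Methylation of the unchelated 4-OH with MeI and K2CO3 in acetone would give allyl 3-chloro-2-hydroxy-4-methoxy-6-methylbenzoate F3. Deallylation with Pd(PPh3)4 (zerovalent palladium) and morpholine in THF would release 3-chloro-2-hydroxy-4-methoxy-6-methylbenzoic acid F4. Trifluoroacetic anhydride in toluene (mixed-anhydride depside esterification) would then join F4 to the free 4-OH of 8 to give 13.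

Step 5. The chlorine acidifies C4–H, so capture of the acylketene by its own C5 enol oxygen (pyranone formation) may outrun bimolecular capture by the phenol; thermal loss of HCl from the α-chloro-β-dicarbonyl unit is a second risk. The fallback sets out from 5 and comes back at 10; it makes the ester before the chlorine is present. Compound 5 would be heated with 8 in toluene at 110 °C to give 3-hydroxy-4-(methoxycarbonyl)-5-methylphenyl 6-(2-methyl-1,3-dioxolan-2-yl)-3,5-dioxohexanoate F5. NCS with catalytic Mg(ClO4)2 in ethyl acetate at 0 °C should chlorinate the most acidic carbon, C4 between the two ketones, to give 3-hydroxy-4-(methoxycarbonyl)-5-methylphenyl 4-chloro-6-(2-methyl-1,3-dioxolan-2-yl)-3,5-dioxohexanoate F6. Pyridinium p-toluenesulfonate in wet acetone would then remove the ketal to give 10.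

Step 3. The monochloride is more acidic than 5 and may be chlorinated a second time, or chlorination may occur at ring carbon C5 of the dioxinone. The fallback sets out from 3 and comes back at 6; it fixes the chlorine on chain C4 before the C4–C5 bond is formed. Compound 3 would be deprotonated with LiN(iPr)2 in THF at −78 °C and the dienolate quenched with hexachloroethane to give 6-(chloromethyl)-2,2-dimethyl-4H-1,3-dioxin-4-one F7. A second γ-deprotonation with LiN(SiMe3)2 at −78 °C and acylation by Weinreb amide 2 would give 6 directly, so that no chlorinating agent meets the keto-dioxinone.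

Further compounds
F1 | step 6 | allyl 4-chloro-3,5,7-trioxooctanoate | CC(=O)CC(=O)C(Cl)C(=O)CC(=O)OCC=C
F2 | step 6 | allyl 3-chloro-2,4-dihydroxy-6-methylbenzoate | C=CCOC(=O)c1c(C)cc(O)c(Cl)c1O
F3 | step 6 | allyl 3-chloro-2-hydroxy-4-methoxy-6-methylbenzoate | C=CCOC(=O)c1c(C)cc(OC)c(Cl)c1O
F4 | step 6 | 3-chloro-2-hydroxy-4-methoxy-6-methylbenzoic acid | OC(=O)c1c(C)cc(OC)c(Cl)c1O
F5 | step 5 | 3-hydroxy-4-(methoxycarbonyl)-5-methylphenyl 6-(2-methyl-1,3-dioxolan-2-yl)-3,5-dioxohexanoate | COC(=O)c1c(C)cc(OC(=O)CC(=O)CC(=O)CC2(C)OCCO2)cc1O
F6 | step 5 | 3-hydroxy-4-(methoxycarbonyl)-5-methylphenyl 4-chloro-6-(2-methyl-1,3-dioxolan-2-yl)-3,5-dioxohexanoate | COC(=O)c1c(C)cc(OC(=O)CC(=O)C(Cl)C(=O)CC2(C)OCCO2)cc1O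
F7 | step 3 | 6-(chloromethyl)-2,2-dimethyl-4H-1,3-dioxin-4-one | CC1(C)OC(=O)C=C(CCl)O1
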